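**Strategy.** Palisadin B is numbered as a 1-benzoxepine. The route rests on cutting the oxepene ring at O1–C2 and at the ring-fusion bond C5a–C9a, which opens the cyclohexane as well. What remains is an open chain: C9a=O1 is a methyl ketone and the five carbons C2–C3–C4–C5–C5a are a trans-vinylcyclopropane (C4, C5, C5a in the three-membered ring), linked by C6–C9 with the secondary bromide in place. A rhodium-catalysed hetero-[5+2] cycloaddition closes both rings at once and sets C2, C5a and C9a. It exploits the allylic-ether array O1–C2–C3=C4–C5–C5a of the seven-membered ring. The primary bromide is made last.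

Key step: step 9

Assumption: the sense of induction of the chiral catalyst in step 7 is taken as drawn; if it proves opposite, the antipodal catalyst is used.

**Step 1**
Reactants: 1 methyl 3,3-dimethylpent-4-enoate; 2 N,O-dimethylhydroxylamine hydrochloride
Product: 3 N-methoxy-N,3,3-trimethylpent-4-enamide
Conditions: iPrMgCl (3 equiv), THF, −20 to 0 °C
Reagents that add atoms: N,O-dimethylhydroxylamine hydrochloride, CNOC.Cl
Why: Aminolysis of the ester by the magnesium amide gives the N-methoxy-N-methylamide, which later lets one hydride reagent stop at the aldehyde.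

**Step 2**
Reactants: 3 N-methoxy-N,3,3-trimethylpent-4-enamide; 4 methyl vinyl ketone
Product: 5 (E)-N-methoxy-N,3,3-trimethyl-6-oxohept-4-enamide
Conditions: second-generation Hoveyda–Grubbs catalyst (5 mol %), 4 (3 equiv), CH2Cl2, 40 °C
Reagents that add atoms: methyl vinyl ketone, CC(=O)C=C
Why: Olefin cross-metathesis of a vinyl group on a quaternary carbon (no homodimerisation) with an electron-poor partner should be E-selective.

**Step 3**
Reactants: 5 (E)-N-methoxy-N,3,3-trimethyl-6-oxohept-4-enamide; 6 trimethylsulfoxonium iodide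
Product: 7 3-[(1R,2R)-2-acetylcyclopropyl]-N-methoxy-N,3-dimethylbutanamide
Conditions: 6, NaH, THF, rt; then 5, LaLi3(biphenyldiolate)3 (10 mol %) of the handedness that delivers (1R,2R)-7, NaI (10 mol %), THF/toluene, −55 °C
Reagents that add atoms: trimethylsulfoxonium iodide, C[S+](C)(C)=O.[I-]
Why: Catalytic asymmetric Corey–Chaykovsky cyclopropanation: conjugate addition of the sulfoxonium ylide to the enone held by the chiral lanthanum–lithium aryloxide, then ring closure, should give the trans-cyclopropane with both stereocentres set by the catalyst.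

**Step 4**
Reactants: 7 3-[(1R,2R)-2-acetylcyclopropyl]-N-methoxy-N,3-dimethylbutanamide; 8 triethyl phosphonoacetate
Product: 9 ethyl (E)-3-{(1R,2R)-2-[4-(methoxy(methyl)amino)-2-methyl-4-oxobutan-2-yl]cyclopropyl}but-2-enoate
Conditions: NaH, THF, 0 °C to reflux; separation of the minor Z-isomer
Reagents that add atoms: triethyl phosphonoacetate, CCOC(=O)CP(=O)(OCC)OCC
Why: Horner–Wadsworth–Emmons olefination of the methyl ketone should place the ester trans to the larger cyclopropyl group.

**Step 5**
Reactants: 9 ethyl (E)-3-{(1R,2R)-2-[4-(methoxy(methyl)amino)-2-methyl-4-oxobutan-2-yl]cyclopropyl}but-2-enoate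
Product: 10 3-{(1R,2R)-2-[(E)-4-hydroxybut-2-en-2-yl]cyclopropyl}-3-methylbutanal
Conditions: i-Bu2AlH (4.5 equiv), CH2Cl2, −78 °C; aq. potassium sodium tartrate
Reagents that add atoms: none
Why: Hydride reduction takes the enoate to the allylic alcohol and the N-methoxy-N-methylamide to a stable aluminium chelate that releases the aldehyde only on work-up.

**Step 6**
Reactants: 10 3-{(1R,2R)-2-[(E)-4-hydroxybut-2-en-2-yl]cyclopropyl}-3-methylbutanal; 11 tert-butyldimethylsilyl chloride
Product: 12 3-{(1R,2R)-2-[(E)-4-(tert-butyldimethylsilyloxy)but-2-en-2-yl]cyclopropyl}-3-methylbutanal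
Conditions: imidazole, CH2Cl2, 0 °C
Reagents that add atoms: tert-butyldimethylsilyl chloride, CC(C)(C)[Si](C)(C)Cl
Why: Silylation of the primary allylic alcohol leaves the aldehyde untouched and masks the future CH2Br carbon as a group that tolerates rhodium.

**Step 7**
Reactants: 12 3-{(1R,2R)-2-[(E)-4-(tert-butyldimethylsilyloxy)but-2-en-2-yl]cyclopropyl}-3-methylbutanal; 13 4,4-dibromo-2,6-di-tert-butylcyclohexa-2,5-dien-1-one; 14 1-(triphenyl-λ5-phosphanylidene)propan-2-one
Product: 16 (S,E)-5-bromo-6-{(1R,2R)-2-[(E)-4-(tert-butyldimethylsilyloxy)but-2-en-2-yl]cyclopropyl}-6-methylhept-3-en-2-one, via α-bromo aldehyde 15 (not isolated)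
Conditions: (2S,5S)-2,5-diphenylpyrrolidine (20 mol %), PhCO2H (20 mol %), H2O, CH2Cl2/pentane, −40 °C; then 14, −40 to 0 °C
Reagents that add atoms: 4,4-dibromo-2,6-di-tert-butylcyclohexa-2,5-dien-1-one, CC(C)(C)C1=CC(Br)(Br)C=C(C(C)(C)C)C1=O; 1-(triphenyl-λ5-phosphanylidene)propan-2-one, CC(=O)C=P(c1ccccc1)(c1ccccc1)c1ccccc1
Why: Enamine-catalysed asymmetric α-bromination sets the C–Br stereocentre under catalyst control, and E-selective Wittig olefination with the stabilised ylide in the same flask removes the configurationally labile aldehyde.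

**Step 8**
Reactants: 16 (S,E)-5-bromo-6-{(1R,2R)-2-[(E)-4-(tert-butyldimethylsilyloxy)but-2-en-2-yl]cyclopropyl}-6-methylhept-3-en-2-one
Product: 17 (S)-5-bromo-6-{(1R,2R)-2-[(E)-4-(tert-butyldimethylsilyloxy)but-2-en-2-yl]cyclopropyl}-6-methylheptan-2-one
Conditions: [(Ph3P)CuH]6 (0.4 equiv), H2O (2 equiv), THF/toluene, 0 °C to rt
Reagents that add atoms: none
Why: Copper hydride conjugate reduction should reduce only the enone C=C, with the enolate protonated by water before it can displace the hindered bromide.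

**Step 9**
Reactants: 17 (S)-5-bromo-6-{(1R,2R)-2-[(E)-4-(tert-butyldimethylsilyloxy)but-2-en-2-yl]cyclopropyl}-6-methylheptan-2-one
Product: 18 (2R,5aS,7S,9aS)-7-bromo-2-[(tert-butyldimethylsilyloxy)methyl]-3,6,6,9a-tetramethyl-2,5,5a,6,7,8,9,9a-octahydro-1-benzoxepine
Conditions: [Rh(cod)2]BF4 (10 mol %), rac-BINAP (10 mol %), (CH2Cl)2, 60 °C
Reagents that add atoms: none
Why: Proposed new method: cationic monovalent rhodium should insert into the vinyl-activated cyclopropane bond between the future C4 and C5a to give a σ-alkyl/π-allyl trivalent rhodacycle; the tethered methyl ketone should then insert into the Rh–C(sp3) bond (six-membered ring closure, forming C5a–C9a), and C–O reductive elimination at the distal allyl terminus should close the oxepene (seven-membered ring closure from an eight-membered oxa-rhodacycle, forming O1–C2). The closest known reactions are the rhodium-catalysed [5+2] cycloadditions of vinylcyclopropanes with alkynes, alkenes and allenes, and the rhodium-catalysed [2+2+2] cycloadditions in which a C=O group is the two-atom partner. C5a keeps the configuration of the cyclopropane carbon because oxidative addition and migratory insertion both go with retention; C2 follows from the (E)-alkene and the trans-cyclopropane, since both new bonds form on the rhodium-bound face of the five-carbon unit, which places H-2 cis to H-5a. C9a is set in a chair-like insertion transition state with bromine equatorial and the bulky rhodium-bound oxygen equatorial, anti to the gem-dimethyl carbon, which leaves the methyl group axial. The step needs cleavage of the more hindered cyclopropane bond and seven- over five-membered C–O closure: the four-carbon tether allows six-ring insertion only at C5a, and seven-ring closure is expected by analogy with the all-carbon [5+2] reactions, where the [3+2] mode is not seen.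

**Step 10**
Reactants: 18 (2R,5aS,7S,9aS)-7-bromo-2-[(tert-butyldimethylsilyloxy)methyl]-3,6,6,9a-tetramethyl-2,5,5a,6,7,8,9,9a-octahydro-1-benzoxepine; 19 triphenylphosphine dibromide
Product: 20 palisadin B, (2R,5aS,7S,9aS)-7-bromo-2-(bromomethyl)-3,6,6,9a-tetramethyl-2,5,5a,6,7,8,9,9a-octahydro-1-benzoxepine
Conditions: Ph3PBr2, CH2Cl2, 0 °C to rt
Reagents that add atoms: triphenylphosphine dibromide, BrP(Br)(c1ccccc1)(c1ccccc1)c1ccccc1
Why: Direct conversion of a primary silyl ether into the bromide by the bromophosphonium salt is an SN2 displacement at CH2 that touches no stereocentre.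

**Compound list**
1 | methyl 3,3-dimethylpent-4-enoate | COC(=O)CC(C)(C)C=C | starting material
2 | N,O-dimethylhydroxylamine hydrochloride | CNOC.Cl | starting material
3 | N-methoxy-N,3,3-trimethylpent-4-enamide | CON(C)C(=O)CC(C)(C)C=C | intermediate
4 | methyl vinyl ketone | CC(=O)C=C | starting material
5 | (E)-N-methoxy-N,3,3-trimethyl-6-oxohept-4-enamide | CON(C)C(=O)CC(C)(C)/C=C/C(C)=O | intermediate
6 | trimethylsulfoxonium iodide | C[S+](C)(C)=O.[I-] | starting material
7 | 3-[(1R,2R)-2-acetylcyclopropyl]-N-methoxy-N,3-dimethylbutanamide | CON(C)C(=O)CC(C)(C)[C@@H]1C[C@H]1C(C)=O | intermediate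
8 | triethyl phosphonoacetate | CCOC(=O)CP(=O)(OCC)OCC | starting material
9 | ethyl (E)-3-{(1R,2R)-2-[4-(methoxy(methyl)amino)-2-methyl-4-oxobutan-2-yl]cyclopropyl}but-2-enoate | CON(C)C(=O)CC(C)(C)[C@@H]1C[C@H]1/C(C)=C/C(=O)OCC | intermediate
10 | 3-{(1R,2R)-2-[(E)-4-hydroxybut-2-en-2-yl]cyclopropyl}-3-methylbutanal | O=CCC(C)(C)[C@@H]1C[C@H]1/C(C)=C/CO | intermediate
11 | tert-butyldimethylsilyl chloride | CC(C)(C)[Si](C)(C)Cl | starting material
12 | 3-{(1R,2R)-2-[(E)-4-(tert-butyldimethylsilyloxy)but-2-en-2-yl]cyclopropyl}-3-methylbutanal | O=CCC(C)(C)[C@@H]1C[C@H]1/C(C)=C/CO[Si](C)(C)C(C)(C)C | intermediate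
13 | 4,4-dibromo-2,6-di-tert-butylcyclohexa-2,5-dien-1-one | CC(C)(C)C1=CC(Br)(Br)C=C(C(C)(C)C)C1=O | starting material
14 | 1-(triphenyl-λ5-phosphanylidene)propan-2-one | CC(=O)C=P(c1ccccc1)(c1ccccc1)c1ccccc1 | starting material
15 | (R)-2-bromo-3-{(1R,2R)-2-[(E)-4-(tert-butyldimethylsilyloxy)but-2-en-2-yl]cyclopropyl}-3-methylbutanal | O=C[C@H](Br)C(C)(C)[C@@H]1C[C@H]1/C(C)=C/CO[Si](C)(C)C(C)(C)C | intermediate (not isolated)
16 | (S,E)-5-bromo-6-{(1R,2R)-2-[(E)-4-(tert-butyldimethylsilyloxy)but-2-en-2-yl]cyclopropyl}-6-methylhept-3-en-2-one | CC(=O)/C=C/[C@H](Br)C(C)(C)[C@@H]1C[C@H]1/C(C)=C/CO[Si](C)(C)C(C)(C)C | intermediate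
17 | (S)-5-bromo-6-{(1R,2R)-2-[(E)-4-(tert-butyldimethylsilyloxy)but-2-en-2-yl]cyclopropyl}-6-methylheptan-2-one | CC(=O)CC[C@H](Br)C(C)(C)[C@@H]1C[C@H]1/C(C)=C/CO[Si](C)(C)C(C)(C)C | intermediate
18 | (2R,5aS,7S,9aS)-7-bromo-2-[(tert-butyldimethylsilyloxy)methyl]-3,6,6,9a-tetramethyl-2,5,5a,6,7,8,9,9a-octahydro-1-benzoxepine | CC1=CC[C@H]2C(C)(C)[C@@H](Br)CC[C@]2(C)O[C@H]1CO[Si](C)(C)C(C)(C)C | intermediate
19 | triphenylphosphine dibromide | BrP(Br)(c1ccccc1)(c1ccccc1)c1ccccc1 | starting material
20 | palisadin B | CC1=CC[C@H]2C(C)(C)[C@@H](Br)CC[C@]2(C)O[C@H]1CBr | target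

**Total step count:** 10. **Longest linear sequence:** 10 steps (1 to 20).

**Steps most likely to fail**

1. Step 9 (Proposed new method). The ketone may fail to insert into the hindered rhodium–alkyl bond, so that the rhodacycle collapses by β-hydride elimination to a diene, or the alkoxide may close at the proximal allyl terminus to a five-membered ether; facial selectivity at C9a may also be poor. The fallback sets out from 3 and comes back at 20; it gives up the cycloaddition and makes the two bonds in separate known steps.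
   - Amide 3 is reduced with i-Bu2AlH to 3,3-dimethylpent-4-enal F1.
   - The bromination/Wittig sequence of step 7 gives, through bromo aldehyde F2 (not isolated), (S,E)-5-bromo-6,6-dimethylocta-3,7-dien-2-one F3.
   - Reduction with [(Ph3P)CuH]6 gives (S)-5-bromo-6,6-dimethyloct-7-en-2-one F4.
   - Cross-metathesis with allyltrimethylsilane (second-generation Grubbs catalyst) gives allylsilane F5.
   - A TiCl4-promoted intramolecular Hosomi–Sakurai reaction forms C5a–C9a through an all-equatorial chair and should give (1S,2S,4S)-4-bromo-2-ethenyl-1,3,3-trimethylcyclohexan-1-ol F6.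
   - Hydroboration with 9-BBN and NaBO3 oxidation give diol F7.
   - Dess–Martin oxidation gives hydroxy aldehyde F8 (in equilibrium with its lactol).
   - Wittig reaction with the ylide from (but-3-en-2-yl)triphenylphosphonium bromide and n-BuLi gives, after separation of the E-isomer, (Z)-dienol F9.
   - Bromoetherification with 2,4,4,6-tetrabromocyclohexa-2,5-dien-1-one in CH2Cl2 at −20 °C closes O1–C2 and gives 20.

2. Step 7. The α-bromo aldehyde may epimerise or lose HBr under the basic ylide, and bromide may be lost from the γ-bromo enone in the following reduction. The fallback sets out from 12 and comes back at 17; it replaces olefination/reduction by an sp3 alkylation.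
   - The same organocatalytic bromination is quenched with NaBH4 to give (R)-bromohydrin F10.
   - Tf2O and 2,6-lutidine give triflate F11.
   - Alkylation with lithiated acetone N,N-dimethylhydrazone at −78 °C gives hydrazone F12.
   - Hydrolysis with aqueous oxalic acid gives 17.

3. Step 3. Conjugate addition of the ylide to the hindered β-tert-alkyl enone may be slow, and enantiofacial control may be poor. The fallback sets out from 5 and comes back at 7; it sets the cyclopropane by substrate direction.
   - Reduction with the (S)-Me-CBS oxazaborolidine and catecholborane gives (R)-allylic alcohol F13.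
   - Hydroxyl-directed Simmons–Smith cyclopropanation (Et2Zn, CH2I2) should give the syn cyclopropyl carbinol F14.
   - Dess–Martin oxidation gives 7.

**Further compounds**
F1 | step 9 | 3,3-dimethylpent-4-enal | O=CCC(C)(C)C=C
F2 | step 9 | (R)-2-bromo-3,3-dimethylpent-4-enal (not isolated) | O=C[C@H](Br)C(C)(C)C=C
F3 | step 9 | (S,E)-5-bromo-6,6-dimethylocta-3,7-dien-2-one | CC(=O)/C=C/[C@H](Br)C(C)(C)C=C
F4 | step 9 | (S)-5-bromo-6,6-dimethyloct-7-en-2-one | CC(=O)CC[C@H](Br)C(C)(C)C=C
F5 | step 9 | (S,E)-5-bromo-6,6-dimethyl-9-(trimethylsilyl)non-7-en-2-one | CC(=O)CC[C@H](Br)C(C)(C)/C=C/C[Si](C)(C)C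
F6 | step 9 | (1S,2S,4S)-4-bromo-2-ethenyl-1,3,3-trimethylcyclohexan-1-ol | C=C[C@H]1C(C)(C)[C@@H](Br)CC[C@]1(C)O
F7 | step 9 | (1S,2S,4S)-4-bromo-2-(2-hydroxyethyl)-1,3,3-trimethylcyclohexan-1-ol | OCC[C@H]1C(C)(C)[C@@H](Br)CC[C@]1(C)O
F8 | step 9 | 2-[(1S,3S,6S)-3-bromo-6-hydroxy-2,2,6-trimethylcyclohexyl]acetaldehyde | O=CC[C@H]1C(C)(C)[C@@H](Br)CC[C@]1(C)O
F9 | step 9 | (1S,2S,4S)-4-bromo-1,3,3-trimethyl-2-[(2Z)-3-methylpenta-2,4-dien-1-yl]cyclohexan-1-ol | C=C/C(C)=C\C[C@H]1C(C)(C)[C@@H](Br)CC[C@]1(C)O
F10 | step 7 | (R)-2-bromo-3-{(1R,2R)-2-[(E)-4-(tert-butyldimethylsilyloxy)but-2-en-2-yl]cyclopropyl}-3-methylbutan-1-ol | OC[C@H](Br)C(C)(C)[C@@H]1C[C@H]1/C(C)=C/CO[Si](C)(C)C(C)(C)C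
F11 | step 7 | (R)-2-bromo-3-{(1R,2R)-2-[(E)-4-(tert-butyldimethylsilyloxy)but-2-en-2-yl]cyclopropyl}-3-methylbutyl trifluoromethanesulfonate | O=S(=O)(OC[C@H](Br)C(C)(C)[C@@H]1C[C@H]1/C(C)=C/CO[Si](C)(C)C(C)(C)C)C(F)(F)F
F12 | step 7 | N,N-dimethylhydrazone of ketone 17 | CC(CC[C@H](Br)C(C)(C)[C@@H]1C[C@H]1/C(C)=C/CO[Si](C)(C)C(C)(C)C)=NN(C)C
F13 | step 3 | (R,E)-6-hydroxy-N-methoxy-N,3,3-trimethylhept-4-enamide | CON(C)C(=O)CC(C)(C)/C=C/[C@@H](C)O
F14 | step 3 | 3-{(1R,2R)-2-[(R)-1-hydroxyethyl]cyclopropyl}-N-methoxy-N,3-dimethylbutanamide | CON(C)C(=O)CC(C)(C)[C@@H]1C[C@H]1[C@@H](C)O
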